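**Plan**

- Retrosynthetic cuts, in order: the C3–C4 bond of ring C (last bond made), the O1–C2 aryl ether, and the C4–C6 bond to ring D; the lower unit is (+)-catechin taken intact.
- Forward: ring D of perbenzylated catechin is blocked at C8 (Br) and iodinated at C6; an Evans glycolate aldol gives the ring-B/C2–C3 hydroxy acid; ring A (4-allyloxy-2-fluorobenzaldehyde) is joined at O1 by SNAr, then its formyl carbon (future C4) takes the ring-D Grignard reagent; ring C closes last.
- Enabling feature: O7 of ring A is para to C4a, so C4 can be the exocyclic carbon of a ring-A para-quinone methide. O3 makes C3 a stabilised α-oxy radical once a carboxyl group is placed on it; that radical closes ring C at C3–C4, the carboxyl leaves as CO2 and the 7-OH is returned.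
- Stereochemistry: lower-unit centres come from (+)-catechin; C2 (R) comes from the auxiliary-controlled aldol and is kept by an SNAr that does not touch the C–O bond; C3 and C4 are set from C2 in the chair-like ring closure (all substituents equatorial).
- Helpers removed later: CO2H on C3 (step 12), allyl on O7 (step 11), Br on C8 of ring D and all benzyl ethers (step 13).

Key step: step 12

Abbreviation in names: ArD = (2R,3S)-3,5,7-tris(benzyloxy)-2-[3,4-bis(benzyloxy)phenyl]-8-bromochroman-6-yl (ring-D unit, bonded through C6).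

Remark: the carbinol carbon of 15 and 16 (future C4) forms as an epimer mixture and the acid-bearing carbon (future C3) keeps its aldol configuration; both become planar in step 12, so neither is controlled earlier.

**Step 1**
Reactants: 1 (+)-catechin
Product: 2 5,7,3',4'-tetra-O-benzyl-(+)-catechin [(2R,3S)-5,7-bis(benzyloxy)-2-[3,4-bis(benzyloxy)phenyl]chroman-3-ol]
Conditions: BnBr (4.4 equiv), K2CO3, DMF, 0 → 25 °C
Reagents that add atoms: benzyl bromide, BrCc1ccccc1
Why: Williamson ether synthesis; carbonate deprotonates only the four phenols, so the secondary 3-OH stays free and no stereocenter is touched.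

**Step 2**
Reactants: 2 5,7,3',4'-tetra-O-benzyl-(+)-catechin
Product: 3 penta-O-benzyl-(+)-catechin [(2R,3S)-3,5,7-tris(benzyloxy)-2-[3,4-bis(benzyloxy)phenyl]chromane]
Conditions: NaH, BnBr, Bu4NI (cat.), DMF, 0 → 25 °C
Reagents that add atoms: benzyl bromide, BrCc1ccccc1
Why: Williamson alkylation of the sodium alkoxide; with all phenols capped, the base-induced ring opening that would epimerise C2 is closed off.

**Step 3**
Reactants: 3 penta-O-benzyl-(+)-catechin
Product: 4 (2R,3S)-3,5,7-tris(benzyloxy)-2-[3,4-bis(benzyloxy)phenyl]-8-bromochromane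
Conditions: NBS (1.0 equiv), CH2Cl2, −78 → 0 °C
Reagents that add atoms: N-bromosuccinimide, O=C1CCC(=O)N1Br
Why: electrophilic aromatic bromination; C8 of ring D should react before the more hindered C6, as is usual for 5,7-di-O-benzyl flavan-3-ols, and the bromine then blocks C8.

**Step 4**
Reactants: 4 8-bromo-penta-O-benzylcatechin
Product: 5 (2R,3S)-3,5,7-tris(benzyloxy)-2-[3,4-bis(benzyloxy)phenyl]-8-bromo-6-iodochromane
Conditions: NIS (1.1 equiv), CF3CO2H (10 mol%), MeCN/CH2Cl2, 0 → 25 °C, dark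
Reagents that add atoms: N-iodosuccinimide, O=C1CCC(=O)N1I
Why: electrophilic aromatic iodination at C6, the only free position of the phloroglucinol-type ring D, which remains far more electron rich than the catechol-type rings.

**Step 5**
Reactants: 6 (S)-4-benzyloxazolidin-2-one
Product: 7 (S)-4-benzyl-3-[(benzyloxy)acetyl]oxazolidin-2-one
Conditions: n-BuLi, THF, −78 °C; then BnOCH2COCl, −78 → 0 °C
Reagents that add atoms: (benzyloxy)acetyl chloride, O=C(Cl)COCc1ccccc1
Why: N-acylation of the lithiated oxazolidinone (loading of the Evans auxiliary).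

**Step 6**
Reactants: 7 (S)-4-benzyl-3-[(benzyloxy)acetyl]oxazolidin-2-one; 8 3,4-bis(benzyloxy)benzaldehyde
Product: 9 (4S)-4-benzyl-3-{(2S,3R)-2-(benzyloxy)-3-[3,4-bis(benzyloxy)phenyl]-3-hydroxypropanoyl}oxazolidin-2-one
Conditions: Bu2BOTf, Et3N, CH2Cl2, −78 → 0 °C; then pH 7 buffer, MeOH, H2O2
Reagents that add atoms: none
Why: Evans boron glycolate aldol; the (Z)-boron enolate reacts through a Zimmerman–Traxler chair on the face away from the benzyl group of the auxiliary, giving the syn (2S,3R) adduct whose carbinol carbon is the future C2 (R).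

**Step 7**
Reactants: 9 aldol adduct
Product: 10 (2S,3R)-2-(benzyloxy)-3-[3,4-bis(benzyloxy)phenyl]-3-hydroxypropanoic acid
Conditions: LiOH, H2O2, THF/H2O, 0 °C; Na2SO3; then cold 1 M HCl to pH 3
Reagents that add atoms: hydrogen peroxide (as LiOOH), OO
Why: hydroperoxide cleavage of the N-acyl oxazolidinone at the exocyclic carbonyl, which should proceed without retro-aldol or epimerisation and returns the auxiliary.

**Step 8**
Reactants: 11 2-fluoro-4-hydroxybenzaldehyde
Product: 12 4-(allyloxy)-2-fluorobenzaldehyde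
Conditions: allyl bromide, K2CO3, acetone, 56 °C
Reagents that add atoms: allyl bromide, C=CCBr
Why: Williamson ether synthesis; allyl is chosen because it survives alkoxide and Grignard reagents and can be removed with palladium without touching benzyl ethers.

**Step 9**
Reactants: 10 hydroxy acid; 12 4-(allyloxy)-2-fluorobenzaldehyde
Product: 13 (2S,3R)-3-[5-(allyloxy)-2-formylphenoxy]-2-(benzyloxy)-3-[3,4-bis(benzyloxy)phenyl]propanoic acid
Conditions: NaH (2.2 equiv), THF/DMF 4:1, 0 °C; then 12, 0 → 25 °C; cold dilute HCl to pH 3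
Reagents that add atoms: none
Why: SNAr of the fluoride ortho to the formyl group by the alkoxide of the carboxylate–alkoxide dianion (which cannot undergo retro-aldol); the new bond is O–aryl, so the carbinol C–O bond is untouched and C2 keeps its (R) configuration.

**Step 10**
Reactants: 5 8-bromo-6-iodo-penta-O-benzylcatechin; 13 aldehyde acid
Product: 15 (2S,3R)-3-{5-(allyloxy)-2-[hydroxy(ArD)methyl]phenoxy}-2-(benzyloxy)-3-[3,4-bis(benzyloxy)phenyl]propanoic acid (carbinol epimers), via arylmagnesium chloride 14 (not isolated)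
Conditions: 5, iPrMgCl·LiCl (1.05 equiv), THF, −20 °C; 13 pretreated with LiN(SiMe3)2 (1.0 equiv), THF, −78 °C, then added; −40 → 0 °C; aq. NH4Cl
Reagents that add atoms: none
Why: iodine–magnesium exchange with the turbo-Grignard reagent is far faster at the iodide than at the bromide, and the aryl Grignard then adds 1,2 to the aldehyde while the acid is masked as its lithium salt; this fixes the ring-D attachment at C6 unambiguously.

**Step 11**
Reactants: 15 allyl-protected benzhydrol acid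
Product: 16 (2S,3R)-2-(benzyloxy)-3-[3,4-bis(benzyloxy)phenyl]-3-{5-hydroxy-2-[hydroxy(ArD)methyl]phenoxy}propanoic acid (carbinol epimers)
Conditions: Pd(PPh3)4 (5 mol%), morpholine (3 equiv), THF, 25 °C; cold pH 4 citrate wash; used at once
Reagents that add atoms: none
Why: Tsuji–Trost-type deallylation; zerovalent palladium ionises the aryl allyl ether and morpholine traps the π-allyl group, while the aryl bromide and benzyl ethers should stay untouched at 25 °C.

**Step 12**
Reactants: 16 phenol benzhydrol acid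
Product: 18 (2R,3S,4S)-3-(benzyloxy)-2-[3,4-bis(benzyloxy)phenyl]-4-ArD-chroman-7-ol, via ring-A para-quinone methide 17 (not isolated)
Conditions: 4 Å MS, MeCN (0.01 M), 40 °C, dark; then Ir[dF(CF3)ppy]2(dtbbpy)PF6 (2 mol%), K2HPO4 (1.5 equiv), DMSO (co-solvent), 450 nm LEDs, 25 °C
Reagents that add atoms: none
Why: Proposed new method: 16 should lose water under catalysis by its own carboxyl group to give the ring-A para-quinone methide 17, whose carboxylate is then oxidised by the excited trivalent iridium complex; loss of CO2 leaves a nucleophilic α-benzyloxy radical at C3 that adds to the exocyclic methide carbon C4, and the resulting ring-A phenoxyl radical is reduced by divalent iridium and protonated, so the closure is redox neutral and returns the 7-OH. The closest known reactions are the intermolecular photoredox decarboxylative 1,6-addition (Giese type) of α-oxy acids to para-quinone methides and the polar 1,6-ring closures of ortho-tethered para-quinone methides to chromans. Ring C closes 6-endo-trig at C4; the 5-exo alternative would attack the fully substituted C4a, restore no aromatic ring and oppose the polarity of the methide, whose largest LUMO coefficient is at C4. C4 is controlled by the methide geometry and by C2: the bulky ring-D aryl sits on the C5 side, away from O1, and so becomes pseudo-equatorial, while the chair-like transition state with the C2 aryl equatorial selects the face that gives 2,4-cis (4S). C3 is controlled by C2 as well: in that chair the benzyloxy group of the planar radical takes the position anti to the C2–O1 bond and next to C2–H, which is equatorial and trans to the C2 aryl (3S). The step needs ring closure to beat β-scission of the C2–O1 bond and simple reduction of the radical, which the intramolecular, highly electrophilic methide, formed completely before irradiation, should secure.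

**Step 13**
Reactants: 18 protected dimer
Product: 19 fisetinidol-(4α→6)-catechin [(2R,3S,4S)-2-(3,4-dihydroxyphenyl)-4-[(2R,3S)-2-(3,4-dihydroxyphenyl)-3,5,7-trihydroxychroman-6-yl]chroman-3,7-diol]
Conditions: H2 (1 atm), Pd(OH)2/C, NaOAc (1.5 equiv), THF/MeOH/H2O, 25 °C
Reagents that add atoms: none
Why: hydrogenolysis of the eight benzyl ethers together with hydrodebromination at C8 of ring D, buffered so that HBr cannot cleave or epimerise the interflavan bond; no stereocenter is involved.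

**Compound list**

1 | (+)-catechin | Oc1cc2c(c(O)c1)C[C@H](O)[C@@H](c1ccc(O)c(O)c1)O2 | starting material
2 | 5,7,3',4'-tetra-O-benzyl-(+)-catechin | c1c(OCc3ccccc3)cc2c(c1OCc1ccccc1)C[C@H](O)[C@@H](c1ccc(OCc3ccccc3)c(OCc3ccccc3)c1)O2 | intermediate
3 | penta-O-benzyl-(+)-catechin | c1c(OCc3ccccc3)cc2c(c1OCc1ccccc1)C[C@H](OCc1ccccc1)[C@@H](c1ccc(OCc3ccccc3)c(OCc3ccccc3)c1)O2 | intermediate
4 | (2R,3S)-3,5,7-tris(benzyloxy)-2-[3,4-bis(benzyloxy)phenyl]-8-bromochromane | c1c(OCc3ccccc3)c(Br)c2c(c1OCc1ccccc1)C[C@H](OCc1ccccc1)[C@@H](c1ccc(OCc3ccccc3)c(OCc3ccccc3)c1)O2 | intermediate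
5 | (2R,3S)-3,5,7-tris(benzyloxy)-2-[3,4-bis(benzyloxy)phenyl]-8-bromo-6-iodochromane | Ic1c(OCc3ccccc3)c(Br)c2c(c1OCc1ccccc1)C[C@H](OCc1ccccc1)[C@@H](c1ccc(OCc3ccccc3)c(OCc3ccccc3)c1)O2 | intermediate
6 | (S)-4-benzyloxazolidin-2-one | O=C1N[C@@H](Cc2ccccc2)CO1 | starting material
7 | (S)-4-benzyl-3-[(benzyloxy)acetyl]oxazolidin-2-one | O=C(COCc1ccccc1)N1[C@@H](Cc2ccccc2)COC1=O | intermediate
8 | 3,4-bis(benzyloxy)benzaldehyde | O=Cc1ccc(OCc2ccccc2)c(OCc2ccccc2)c1 | starting material
9 | (4S)-4-benzyl-3-{(2S,3R)-2-(benzyloxy)-3-[3,4-bis(benzyloxy)phenyl]-3-hydroxypropanoyl}oxazolidin-2-one | O[C@H](c1ccc(OCc2ccccc2)c(OCc2ccccc2)c1)[C@H](OCc1ccccc1)C(=O)N1[C@@H](Cc2ccccc2)COC1=O | intermediate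
10 | (2S,3R)-2-(benzyloxy)-3-[3,4-bis(benzyloxy)phenyl]-3-hydroxypropanoic acid | O[C@H](c1ccc(OCc2ccccc2)c(OCc2ccccc2)c1)[C@H](OCc1ccccc1)C(O)=O | intermediate
11 | 2-fluoro-4-hydroxybenzaldehyde | O=Cc1ccc(O)cc1F | starting material
12 | 4-(allyloxy)-2-fluorobenzaldehyde | C=CCOc1ccc(C=O)c(F)c1 | intermediate
13 | (2S,3R)-3-[5-(allyloxy)-2-formylphenoxy]-2-(benzyloxy)-3-[3,4-bis(benzyloxy)phenyl]propanoic acid | C=CCOc1ccc(C=O)c(c1)O[C@H](c1ccc(OCc2ccccc2)c(OCc2ccccc2)c1)[C@H](OCc1ccccc1)C(O)=O | intermediate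
14 | ArD-magnesium chloride (LiCl complex), the 6-magnesio derivative of 4 | Cl[Mg]c1c(OCc3ccccc3)c(Br)c2c(c1OCc1ccccc1)C[C@H](OCc1ccccc1)[C@@H](c1ccc(OCc3ccccc3)c(OCc3ccccc3)c1)O2 | intermediate (not isolated)
15 | (2S,3R)-3-{5-(allyloxy)-2-[hydroxy(ArD)methyl]phenoxy}-2-(benzyloxy)-3-[3,4-bis(benzyloxy)phenyl]propanoic acid, carbinol epimers | C=CCOc1ccc(C(O)c2c(OCc4ccccc4)c(Br)c3c(c2OCc2ccccc2)C[C@H](OCc2ccccc2)[C@@H](c2ccc(OCc4ccccc4)c(OCc4ccccc4)c2)O3)c(c1)O[C@H](c1ccc(OCc2ccccc2)c(OCc2ccccc2)c1)[C@H](OCc1ccccc1)C(O)=O | intermediate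
16 | (2S,3R)-2-(benzyloxy)-3-[3,4-bis(benzyloxy)phenyl]-3-{5-hydroxy-2-[hydroxy(ArD)methyl]phenoxy}propanoic acid, carbinol epimers | Oc1ccc(C(O)c2c(OCc4ccccc4)c(Br)c3c(c2OCc2ccccc2)C[C@H](OCc2ccccc2)[C@@H](c2ccc(OCc4ccccc4)c(OCc4ccccc4)c2)O3)c(c1)O[C@H](c1ccc(OCc2ccccc2)c(OCc2ccccc2)c1)[C@H](OCc1ccccc1)C(O)=O | intermediate
17 | ring-A para-quinone methide: (2S,3R)-2-(benzyloxy)-3-[3,4-bis(benzyloxy)phenyl]-3-{[(6E)-6-(ArD-methylidene)-3-oxocyclohexa-1,4-dien-1-yl]oxy}propanoic acid | O=C1C=C/C(=C\c2c(OCc4ccccc4)c(Br)c3c(c2OCc2ccccc2)C[C@H](OCc2ccccc2)[C@@H](c2ccc(OCc4ccccc4)c(OCc4ccccc4)c2)O3)C(=C1)O[C@H](c1ccc(OCc2ccccc2)c(OCc2ccccc2)c1)[C@H](OCc1ccccc1)C(O)=O | intermediate (not isolated)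
18 | (2R,3S,4S)-3-(benzyloxy)-2-[3,4-bis(benzyloxy)phenyl]-4-ArD-chroman-7-ol | Oc1ccc2c(c1)O[C@H](c1ccc(OCc3ccccc3)c(OCc3ccccc3)c1)[C@@H](OCc1ccccc1)[C@@H]2c1c(OCc3ccccc3)c(Br)c2c(c1OCc1ccccc1)C[C@H](OCc1ccccc1)[C@@H](c1ccc(OCc3ccccc3)c(OCc3ccccc3)c1)O2 | intermediate
19 | fisetinidol-(4α→6)-catechin (CNP0141631.1) | Oc1ccc2c(c1)O[C@H](c1ccc(O)c(O)c1)[C@@H](O)[C@@H]2c1c(O)cc2c(c1O)C[C@H](O)[C@@H](c1ccc(O)c(O)c1)O2 | target

**Step count**

Total: 13 steps. Longest linear sequence: 8 steps (1–4, then 10–13; the branch 5–7, 9, then 10–13 is equally long).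

**Steps most likely to fail**

Step 12 (proposed new method). What may go wrong: the methide is not fully formed before light is applied, so the radical is merely reduced; the ring closure loses facial control at C3 or C4; or the radical fragments at the C2–O1 bond. The fallback uses known reactions, sets out from 5 (as its Grignard reagent 14) and from 8, and comes back to the route at 19. Reagent 14 is added to commercial 4-(benzyloxy)-2-fluorobenzaldehyde to give the diaryl carbinol [4-(benzyloxy)-2-fluorophenyl](ArD)methanol F1, which MnO2 oxidises to the benzophenone [4-(benzyloxy)-2-fluorophenyl](ArD)methanone F2. Aldehyde 8 is vinylated enantioselectively (divinylzinc, Ti(OiPr)4/TADDOL) to (S)-1-[3,4-bis(benzyloxy)phenyl]prop-2-en-1-ol F3. The sodium alkoxide of F3 displaces the ketone-activated fluoride of F2 (SNAr, retention) to give the allylic aryl ether {4-(benzyloxy)-2-[(1S)-1-[3,4-bis(benzyloxy)phenyl]prop-2-en-1-yl]oxyphenyl}(ArD)methanone F4. Wittig methylenation (Ph3PCH3Br, KOtBu) gives the 1,1-diarylethene F5. Ring-closing metathesis (second-generation Grubbs catalyst, toluene, 80 °C) closes ring C at C3=C4 to (2S)-7-(benzyloxy)-2-[3,4-bis(benzyloxy)phenyl]-4-ArD-2H-chromene F6. Hydroboration–oxidation (BH3·THF; then NaOH, H2O2) should deliver boron to C3 and hydrogen to C4 on the face away from the C2 aryl group, giving the 2,3-trans-3,4-trans alcohol (2R,3S,4S)-7-(benzyloxy)-2-[3,4-bis(benzyloxy)phenyl]-4-ArD-chroman-3-ol F7. Hydrogenolysis under the conditions of step 13 gives 19.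

Step 9. What may go wrong: the alkoxide adds to the formyl group or transfers hydride to it instead of displacing fluoride, or the displacement is too slow at a temperature the dianion tolerates. The fallback sets out from 10 and comes back at 13. Commercial 2-fluoro-4-hydroxybenzonitrile is allylated (allyl bromide, K2CO3) to 4-(allyloxy)-2-fluorobenzonitrile F8. The dianion of 10 (NaH, DMF) displaces its fluoride, the nitrile being a stronger activator that cannot take up hydride, to give the nitrile acid (2S,3R)-3-[5-(allyloxy)-2-cyanophenoxy]-2-(benzyloxy)-3-[3,4-bis(benzyloxy)phenyl]propanoic acid F9. Reduction with iBu2AlH (CH2Cl2, −78 °C) and mild aqueous acid hydrolysis of the aldimine give 13.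

Step 10. What may go wrong: the arylmagnesium reagent is quenched by incompletely masked acid, the halogen–magnesium exchange is incomplete, or addition to the hindered, salt-bearing aldehyde stalls. The fallback sets out from 5 (via 14), 12 and 10 and comes back at 15. Reagent 14 is added to the simple aldehyde 12 to give the fluoro carbinol [4-(allyloxy)-2-fluorophenyl](ArD)methanol F10. MnO2 gives the benzophenone [4-(allyloxy)-2-fluorophenyl](ArD)methanone F11. The dianion of 10 displaces the ketone-activated fluoride (NaH, THF/DMF) to give the keto acid (2S,3R)-3-[5-(allyloxy)-2-(ArD-carbonyl)phenoxy]-2-(benzyloxy)-3-[3,4-bis(benzyloxy)phenyl]propanoic acid F12, and NaBH4 (THF/MeOH) reduces the ketone to 15.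

**Further compounds**

F1 | step 12 | [4-(benzyloxy)-2-fluorophenyl](ArD)methanol | OC(c1ccc(OCc5ccccc5)cc1F)c2c(OCc4ccccc4)c(Br)c3c(c2OCc2ccccc2)C[C@H](OCc2ccccc2)[C@@H](c2ccc(OCc4ccccc4)c(OCc4ccccc4)c2)O3
F2 | step 12 | [4-(benzyloxy)-2-fluorophenyl](ArD)methanone | O=C(c1ccc(OCc5ccccc5)cc1F)c2c(OCc4ccccc4)c(Br)c3c(c2OCc2ccccc2)C[C@H](OCc2ccccc2)[C@@H](c2ccc(OCc4ccccc4)c(OCc4ccccc4)c2)O3
F3 | step 12 | (S)-1-[3,4-bis(benzyloxy)phenyl]prop-2-en-1-ol | O[C@H](c1ccc(OCc2ccccc2)c(OCc2ccccc2)c1)C=C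
F4 | step 12 | {4-(benzyloxy)-2-[(1S)-1-[3,4-bis(benzyloxy)phenyl]prop-2-en-1-yl]oxyphenyl}(ArD)methanone | O=C(c1ccc(OCc5ccccc5)cc1O[C@H](c5ccc(OCc6ccccc6)c(OCc6ccccc6)c5)C=C)c2c(OCc4ccccc4)c(Br)c3c(c2OCc2ccccc2)C[C@H](OCc2ccccc2)[C@@H](c2ccc(OCc4ccccc4)c(OCc4ccccc4)c2)O3
F5 | step 12 | 1-{4-(benzyloxy)-2-[(1S)-1-[3,4-bis(benzyloxy)phenyl]prop-2-en-1-yl]oxyphenyl}-1-(ArD)ethene | C=C(c1ccc(OCc5ccccc5)cc1O[C@H](c5ccc(OCc6ccccc6)c(OCc6ccccc6)c5)C=C)c2c(OCc4ccccc4)c(Br)c3c(c2OCc2ccccc2)C[C@H](OCc2ccccc2)[C@@H](c2ccc(OCc4ccccc4)c(OCc4ccccc4)c2)O3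
F6 | step 12 | (2S)-7-(benzyloxy)-2-[3,4-bis(benzyloxy)phenyl]-4-ArD-2H-chromene | O(Cc1ccccc1)c1ccc2c(c1)O[C@H](c1ccc(OCc3ccccc3)c(OCc3ccccc3)c1)C=C2c1c(OCc3ccccc3)c(Br)c2c(c1OCc1ccccc1)C[C@H](OCc1ccccc1)[C@@H](c1ccc(OCc3ccccc3)c(OCc3ccccc3)c1)O2
F7 | step 12 | (2R,3S,4S)-7-(benzyloxy)-2-[3,4-bis(benzyloxy)phenyl]-4-ArD-chroman-3-ol | O(Cc1ccccc1)c1ccc2c(c1)O[C@H](c1ccc(OCc3ccccc3)c(OCc3ccccc3)c1)[C@@H](O)[C@@H]2c1c(OCc3ccccc3)c(Br)c2c(c1OCc1ccccc1)C[C@H](OCc1ccccc1)[C@@H](c1ccc(OCc3ccccc3)c(OCc3ccccc3)c1)O2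
F8 | step 9 | 4-(allyloxy)-2-fluorobenzonitrile | N#Cc1ccc(OCC=C)cc1F
F9 | step 9 | (2S,3R)-3-[5-(allyloxy)-2-cyanophenoxy]-2-(benzyloxy)-3-[3,4-bis(benzyloxy)phenyl]propanoic acid | C=CCOc1ccc(C#N)c(c1)O[C@H](c1ccc(OCc2ccccc2)c(OCc2ccccc2)c1)[C@H](OCc1ccccc1)C(O)=O
F10 | step 10 | [4-(allyloxy)-2-fluorophenyl](ArD)methanol | C=CCOc1ccc(C(O)c2c(OCc4ccccc4)c(Br)c3c(c2OCc2ccccc2)C[C@H](OCc2ccccc2)[C@@H](c2ccc(OCc4ccccc4)c(OCc4ccccc4)c2)O3)c(F)c1
F11 | step 10 | [4-(allyloxy)-2-fluorophenyl](ArD)methanone | C=CCOc1ccc(C(=O)c2c(OCc4ccccc4)c(Br)c3c(c2OCc2ccccc2)C[C@H](OCc2ccccc2)[C@@H](c2ccc(OCc4ccccc4)c(OCc4ccccc4)c2)O3)c(F)c1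
F12 | step 10 | (2S,3R)-3-[5-(allyloxy)-2-(ArD-carbonyl)phenoxy]-2-(benzyloxy)-3-[3,4-bis(benzyloxy)phenyl]propanoic acid | C=CCOc1ccc(C(=O)c2c(OCc4ccccc4)c(Br)c3c(c2OCc2ccccc2)C[C@H](OCc2ccccc2)[C@@H](c2ccc(OCc4ccccc4)c(OCc4ccccc4)c2)O3)c(c1)O[C@H](c1ccc(OCc2ccccc2)c(OCc2ccccc2)c1)[C@H](OCc1ccccc1)C(O)=O
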